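The route rests on cutting C2–C3 of the dihydropyran ring (ring B), the bond between the O1-bearing CMe2 carbon and the carbinol carbon. The feature exploited is the vicinal O1–C2–C3–O array. Both carbons are carbonyl-type acceptor carbons, so joining them needs polarity reversal, and O1 plus two methyl groups stabilise a radical at C2. An N-heterocyclic carbene turns a C3 aldehyde into an electron-rich Breslow enolate that reduces a redox-active ester on C2. Loss of CO2 and radical–radical coupling close ring B as a chroman-3-one and build the fully substituted C2 in one operation. The precursor is an open-chain aryloxyisobutyric phthalimide ester with an ortho CH2CHO arm. Catalyst-controlled reduction then sets C3.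

Key step: step 6

Remark on the chemistry: chroman numbering is used for all bicyclic compounds (O1, C2 = CMe2, C3 = carbinol carbon, C4 = CH2, C4a, C5 to C8, C8a). Ring A is the benzene ring and ring B the pyran ring. By the CIP rules the stereocenter of the target is 3R.

Step 1
Reactants: 1 2,4,6-trihydroxyacetophenone; 2 benzyl bromide
Product: 3 1-[2,4-bis(benzyloxy)-6-hydroxyphenyl]ethanone
Conditions: BnBr (2.1 equiv), K2CO3 (2.2 equiv), DMF, rt to 50 °C
Reagents that add atoms: benzyl bromide, BrCc1ccccc1
Why: Williamson etherification, in which the free 4-OH and one of the two equivalent ortho OH groups are benzylated while the last OH is held in a hydrogen bond to the acetyl carbonyl and stays unreactive toward a carbonate base at moderate temperature.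

Step 2
Reactants: 3 1-[2,4-bis(benzyloxy)-6-hydroxyphenyl]ethanone; 4 allyl bromide
Product: 5 1-[2-(allyloxy)-4,6-bis(benzyloxy)phenyl]ethanone
Conditions: allyl bromide (1.5 equiv), K2CO3 (2 equiv), DMF, 60 °C
Reagents that add atoms: allyl bromide, C=CCBr
Why: Williamson etherification under more forcing conditions, where a polar aprotic solvent, heat and a reactive allylic halide overcome the hydrogen bond of the one remaining phenol.

Step 3
Reactants: 5 1-[2-(allyloxy)-4,6-bis(benzyloxy)phenyl]ethanone
Product: 6 1-[3-allyl-4,6-bis(benzyloxy)-2-hydroxyphenyl]ethanone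
Conditions: N,N-diethylaniline, 200 °C, Ar
Reagents that add atoms: none
Why: Aromatic Claisen rearrangement ([3,3]-sigmatropic shift), in which one ortho position is blocked by the acetyl group so that the allyl group can only migrate to the free CH between the two oxygen-bearing carbons, and rearomatisation sets free exactly the phenol oxygen that becomes O1.

Step 4
Reactants: 6 1-[3-allyl-4,6-bis(benzyloxy)-2-hydroxyphenyl]ethanone; 7 2-bromo-2-methylpropanoic acid
Product: 8 2-[2-acetyl-6-allyl-3,5-bis(benzyloxy)phenoxy]-2-methylpropanoic acid
Conditions: powdered NaOH (excess), 7 (2.5 equiv, in portions), 2-butanone, 50 °C; then aq. HCl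
Reagents that add atoms: 2-bromo-2-methylpropanoic acid, CC(C)(Br)C(=O)O
Why: O-alkylation of the phenoxide by the alpha-bromo carboxylate, which loses bromide with help from the neighbouring carboxylate so that the tertiary carbon is attacked through a loose and sterically undemanding transition state, the only free OH of 6 being the future O1.

Step 5
Reactants: 8 2-[2-acetyl-6-allyl-3,5-bis(benzyloxy)phenoxy]-2-methylpropanoic acid
Product: 9 2-[2-acetyl-3,5-bis(benzyloxy)-6-(2-oxoethyl)phenoxy]-2-methylpropanoic acid
Conditions: OsO4 (2 mol %), NaIO4 (4 equiv), 2,6-lutidine (2 equiv), dioxane–H2O 3:1, rt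
Reagents that add atoms: OsO4, O=[Os](=O)(=O)=O (catalytic oxygen carrier); NaIO4, [Na+].[O-]I(=O)(=O)=O (terminal oxygen source)
Why: Lemieux–Johnson oxidation, in which catalytic dihydroxylation of the only alkene and periodate cleavage of the diol remove the terminal carbon and leave the arylacetaldehyde, whose two flanking oxygen atoms are blocked so that neither a lactol nor a benzofuran can form.

Step 6
Reactants: 9 2-[2-acetyl-3,5-bis(benzyloxy)-6-(2-oxoethyl)phenoxy]-2-methylpropanoic acid; 10 N-hydroxyphthalimide
Product: 12 8-acetyl-5,7-bis(benzyloxy)-2,2-dimethylchroman-3-one, via phthalimide active ester 11 (not isolated)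
Conditions: 10 (1.0 equiv), N,N'-diisopropylcarbodiimide (1.05 equiv), DMAP (5 mol %), CH2Cl2, 0 °C to rt; filter, evaporate; then 3-(2,6-diisopropylphenyl)-5,6,7,8-tetrahydro-4H-cyclohepta[d]thiazol-3-ium perchlorate (15 mol %), Cs2CO3 (30 mol %), DMSO (0.02 M), 60 °C, Ar
Reagents that add atoms: none
Why: Carbodiimide (Steglich-type) esterification first converts acid 9 into the redox-active ester 11; the carbene released from the thiazolium salt then adds to the aldehyde carbon C3 and proton transfer plus deprotonation give a Breslow enolate, so that the normally electrophilic C3 becomes a strong one-electron donor; electron transfer to the phthalimide ester of the same molecule, N–O cleavage and loss of CO2 leave a persistent ketyl-type radical at C3 and a transient tertiary radical at C2 that O1 stabilises, and their recombination followed by expulsion of the carbene gives ketone 12. The closest known reaction type is the N-heterocyclic-carbene-catalysed decarboxylative radical alkylation of aliphatic aldehydes by tertiary N-acyloxyphthalimides to dialkyl ketones, run here within one molecule. The only ring that closes, the pyranone ring B, closes by radical–radical coupling of a 1,6-diradical, helped by the ortho placing of both arms on ring A and by the gem-dimethyl effect at C2. No stereocenter is formed, because C2 bears two methyl groups and C3 is trigonal; C3 is set in step 7. The step needs carbene addition and electron transfer to outrun base-induced enolisation of the arylacetaldehyde (aldol reaction or acyl transfer to C4), which the neopentyl-like shielding of the ester carbonyl, substoichiometric Cs2CO3 and high dilution should secure. The 8-acetyl group stays out because a hindered, electron-rich ketone forms no Breslow intermediate and sits meta to the C4 arm, and the benzyl ethers on O5 and O7 prevent lactol or benzofuran formation.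

Step 7
Reactants: 12 8-acetyl-5,7-bis(benzyloxy)-2,2-dimethylchroman-3-one
Product: 13 1-[(3R)-5,7-bis(benzyloxy)-3-hydroxy-2,2-dimethylchroman-8-yl]ethanone
Conditions: (S)-2-methyl-CBS-oxazaborolidine [(3aS)-1-methyl-3,3-diphenyltetrahydro-3H-pyrrolo[1,2-c][1,3,2]oxazaborole] (20 mol %), BH3·SMe2 (0.7 equiv), THF, −20 °C, slow addition of 12; MeOH, then aqueous work-up
Reagents that add atoms: none
Why: Corey–Bakshi–Shibata reduction, in which the ring ketone binds to the catalyst boron with the quaternary C2 (CMe2OAr) as the large group and C4H2 as the small group, so that the (S)-catalyst should deliver hydride to the Si face of C3 and give 3R (the same sense as for tert-alkyl methyl ketones), while the acetyl carbonyl with its two ortho alkoxy groups is too hindered and electron-rich to compete at low temperature with a limited amount of borane.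

Step 8
Reactants: 13 1-[(3R)-5,7-bis(benzyloxy)-3-hydroxy-2,2-dimethylchroman-8-yl]ethanone
Product: 14 1-[(3R)-3,5,7-trihydroxy-2,2-dimethylchroman-8-yl]ethanone
Conditions: H2 (1 atm), Pd/C (10 wt % Pd), EtOAc–MeOH 1:1, rt
Reagents that add atoms: none
Why: Hydrogenolysis of the two benzyl aryl ethers over palladium, under which the homobenzylic C3–OH, the ring ether and the aryl ketone should survive at one atmosphere and room temperature and C3 is not touched.

Step 9
Reactants: 14 1-[(3R)-3,5,7-trihydroxy-2,2-dimethylchroman-8-yl]ethanone; 15 geranyl bromide
Product: 16 1-[(3R)-5-{[(2E)-3,7-dimethylocta-2,6-dien-1-yl]oxy}-3,7-dihydroxy-2,2-dimethylchroman-8-yl]ethanone (target)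
Conditions: geranyl bromide (1.05 equiv), K2CO3 (1.2 equiv), acetone, rt to 40 °C
Reagents that add atoms: geranyl bromide, BrC/C=C(\C)CCC=C(C)C
Why: Regioselective Williamson etherification, in which the 5-OH (para to the acetyl group, the most acidic and not hydrogen-bonded) displaces bromide by SN2 with the E alkene kept, whereas the 7-OH is tied to the acetyl carbonyl and the aliphatic 3-OH is not deprotonated by carbonate.

Compound list
1 | 2,4,6-trihydroxyacetophenone | CC(=O)c1c(O)cc(O)cc1O | starting material
2 | benzyl bromide | BrCc1ccccc1 | starting material
3 | 1-[2,4-bis(benzyloxy)-6-hydroxyphenyl]ethanone | CC(=O)c1c(O)cc(OCc2ccccc2)cc1OCc1ccccc1 | intermediate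
4 | allyl bromide | C=CCBr | starting material
5 | 1-[2-(allyloxy)-4,6-bis(benzyloxy)phenyl]ethanone | CC(=O)c1c(OCC=C)cc(OCc2ccccc2)cc1OCc1ccccc1 | intermediate
6 | 1-[3-allyl-4,6-bis(benzyloxy)-2-hydroxyphenyl]ethanone | CC(=O)c1c(O)c(CC=C)c(OCc2ccccc2)cc1OCc1ccccc1 | intermediate
7 | 2-bromo-2-methylpropanoic acid | CC(C)(Br)C(=O)O | starting material
8 | 2-[2-acetyl-6-allyl-3,5-bis(benzyloxy)phenoxy]-2-methylpropanoic acid | CC(=O)c1c(OC(C)(C)C(=O)O)c(CC=C)c(OCc2ccccc2)cc1OCc1ccccc1 | intermediate
9 | 2-[2-acetyl-3,5-bis(benzyloxy)-6-(2-oxoethyl)phenoxy]-2-methylpropanoic acid | CC(=O)c1c(OC(C)(C)C(=O)O)c(CC=O)c(OCc2ccccc2)cc1OCc1ccccc1 | intermediate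
10 | N-hydroxyphthalimide | O=C1c2ccccc2C(=O)N1O | starting material
11 | 1,3-dioxoisoindolin-2-yl 2-[2-acetyl-3,5-bis(benzyloxy)-6-(2-oxoethyl)phenoxy]-2-methylpropanoate | CC(=O)c1c(OC(C)(C)C(=O)ON2C(=O)c3ccccc3C2=O)c(CC=O)c(OCc2ccccc2)cc1OCc1ccccc1 | intermediate
12 | 8-acetyl-5,7-bis(benzyloxy)-2,2-dimethylchroman-3-one | CC(=O)c1c(OCc2ccccc2)cc(OCc2ccccc2)c2c1OC(C)(C)C(=O)C2 | intermediate
13 | 1-[(3R)-5,7-bis(benzyloxy)-3-hydroxy-2,2-dimethylchroman-8-yl]ethanone | CC(=O)c1c(OCc2ccccc2)cc(OCc2ccccc2)c2c1OC(C)(C)[C@H](O)C2 | intermediate
14 | 1-[(3R)-3,5,7-trihydroxy-2,2-dimethylchroman-8-yl]ethanone | CC(=O)c1c(O)cc(O)c2c1OC(C)(C)[C@H](O)C2 | intermediate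
15 | geranyl bromide, (2E)-1-bromo-3,7-dimethylocta-2,6-diene | BrC/C=C(\C)CCC=C(C)C | starting material
16 | 1-[(3R)-5-{[(2E)-3,7-dimethylocta-2,6-dien-1-yl]oxy}-3,7-dihydroxy-2,2-dimethylchroman-8-yl]ethanone | CC(=O)c1c(O)cc(OC/C=C(\C)CCC=C(C)C)c2c1OC(C)(C)[C@H](O)C2 | target

Total step count: 9. Longest linear sequence: 9 steps (from 1 to 16).

Steps most likely to fail

Step 6. Carbonate may enolise the arylacetaldehyde faster than the carbene adds, which would lead to aldol condensation or acyl transfer from the active ester to C4. The carbene may also attack the ester carbonyl, or the C2 radical may pick up a hydrogen atom before it couples. The fallback replaces radical–radical coupling by a base-free radical–polar crossover that still closes ring B at C2–C3. It sets out from 11, now isolated by a short silica filtration after the carbodiimide coupling. With CrCl2 (4 equiv) in THF–DMF at rt, divalent chromium reduces the phthalimide ester and CO2 is lost. A second divalent chromium captures the C2 radical, and the tertiary alkylchromium adds to the aldehyde of the same molecule (decarboxylative Nozaki–Hiyama–Kishi-type addition). Aqueous work-up should give racemic 1-[5,7-bis(benzyloxy)-3-hydroxy-2,2-dimethylchroman-8-yl]ethanone F1. Dess–Martin periodinane in CH2Cl2 oxidises it to 12, where the route is rejoined.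

Step 4. Substitution at the crowded, hydrogen-bonded phenoxide may be so slow that the bromo acid is used up by elimination and hydrolysis. The fallback is a Bargellini reaction that sets out from 6, using 1,1,1-trichloro-2-methylpropan-2-ol and powdered NaOH in acetone at 0 °C to rt. The gem-dichloro epoxide formed in the flask is a far more reactive electrophile, and the phenoxide opens it at its tertiary carbon. The resulting acyl chloride is hydrolysed in the same flask. Using the preformed trichloro alcohol at low temperature keeps carbene addition to the allyl group down. The fallback comes back to the route at 8 and passes through no new isolable compound (none, F0).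

Step 7. Hydride may also be delivered to the 8-acetyl carbonyl. Facial discrimination may be poor if O1 or enolisation toward C4 disturbs the binding of the ketone to the catalyst. The fallback moves the deprotection forward and sets C3 by biocatalysis. It sets out from 12, which is hydrogenolysed (H2, Pd/C, EtOAc–MeOH, rt) to 8-acetyl-5,7-dihydroxy-2,2-dimethylchroman-3-one F2. An R-selective NADPH-dependent ketoreductase (isopropanol or glucose/glucose dehydrogenase recycling, phosphate buffer with DMSO, 30 °C) should then reduce only the ring ketone. The fallback comes back to the route at 14.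

Further compounds
F1 | step 6 | racemic 1-[5,7-bis(benzyloxy)-3-hydroxy-2,2-dimethylchroman-8-yl]ethanone | CC(=O)c1c(OCc2ccccc2)cc(OCc2ccccc2)c2c1OC(C)(C)C(O)C2
F0 | step 4 | none | none
F2 | step 7 | 8-acetyl-5,7-dihydroxy-2,2-dimethylchroman-3-one | CC(=O)c1c(O)cc(O)c2c1OC(C)(C)C(=O)C2
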